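The acyl chain of the target, from C2 to C23, is an unbranched run of CH2 groups ending in CH3, with no substituent, heteroatom or stereocentre. Any internal C–C bond can therefore be built as C=C and hydrogenated away without trace. The phenyl ring, the only ring, is bought in and stays a spectator.
Cuts: the first is C10–C11 (retro-hydrogenation to C10=C11, then retro-cross-metathesis). It divides the odd 23 carbons into C1–C10, from a C11 ω-alkenoate that sheds its =CH2, and C11–C23, from a C14 1-alkene that sheds its =CH2. The second is the acyl C1–O bond of the ester.
Forward: undec-10-enoic acid 1 and 2-phenylethanol 2 are condensed to ester 3; 3 and 1-tetradecene 4 are joined at C10=C11 to give 5; 5 is saturated to the target 6. No ring is formed at any stage.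
Stereochemistry: none has to be created. The only stereo-element of the route, the E/Z geometry of C10=C11 in 5, disappears in the last step.

Key step: step 2

Remark on the chemistry: 6 has no stereocentre and no stereogenic double bond, so it is a single achiral species and the demand for one enantiomer is met by any route. Compound 5 is drawn as its expected major E isomer, and any Z isomer present converges on the same product in step 3.

Step 1
Reactants: 1 undec-10-enoic acid; 2 2-phenylethanol
Product: 3 2-phenylethyl undec-10-enoate
Conditions: p-TsOH·H2O (5 mol %), toluene, reflux, Dean–Stark trap
Reagents that add atoms: none
Why: Fischer esterification of an unhindered primary alcohol with an unbranched acid is an equilibrium that azeotropic removal of water should drive to completion, and neither the isolated terminal alkene nor the phenyl ring reacts with catalytic sulfonic acid in toluene.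

Step 2
Reactants: 3 2-phenylethyl undec-10-enoate; 4 1-tetradecene
Product: 5 2-phenylethyl (E)-tricos-10-enoate
Conditions: 4 (4 equiv, filtered through basic alumina), (H2IMes)(PCy3)Cl2Ru=CHPh (2 mol %), 1,4-benzoquinone (10 mol %), degassed CH2Cl2, 40 °C, Ar sweep; then ethyl vinyl ether; SiO2
Reagents that add atoms: none
Why: This is an olefin cross-metathesis by the metallacyclobutane mechanism: the ruthenium alkylidene adds to a terminal C=C in a [2+2] sense, the ruthenacyclobutane opens the other way, and alternation between the two alkenes joins C10 of 3 to C2 of 4 (C11 of the new chain) while the two =CH2 termini leave as ethene, whose removal in the argon stream pulls the exchange forward. The closest known reaction type is the cross-metathesis of ω-unsaturated fatty esters with linear 1-alkenes by second-generation ruthenium carbenes. No ring is closed and no stereocentre is created; the C10=C11 geometry should settle mainly on E under thermodynamic control and does not matter because step 3 deletes it. The first selectivity needed is cross- over self-coupling: both partners are unhindered monosubstituted alkenes of equal reactivity, so the outcome is statistical, and it is tilted towards 5 by the fourfold excess of 4 and by the fact that the symmetrical internal alkenes from self-coupling are themselves substrates and re-enter the exchange. The ester of 3 lies eight methylenes from the alkene and cannot chelate ruthenium, yet it gives 5 a polarity between that of the ester-free hydrocarbons and that of the diester from self-coupling of 3, so silica gel should sort the three classes. The second selectivity needed is positional fidelity, since migration of a C=C before exchange would give inseparable C22 and C24 homologues; 1,4-benzoquinone intercepts the ruthenium hydrides responsible, the temperature stays at 40 °C, and ethyl vinyl ether deactivates the carbene before concentration.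

Step 3
Reactants: 5 2-phenylethyl (E)-tricos-10-enoate
Product: 6 2-phenylethyl tricosanoate
Conditions: H2 (1 atm), 10% Pd/C, EtOAc, rt
Reagents that add atoms: none
Why: Heterogeneous catalytic hydrogenation should saturate an unhindered 1,2-disubstituted alkene at ambient pressure whatever its geometry or any migration along the chain on the palladium surface, while the ester C–O bond is homobenzylic rather than benzylic and so resists hydrogenolysis, and the benzene ring is not reduced under such mild conditions.

Compound list
1 | undec-10-enoic acid | C=CCCCCCCCCC(=O)O | starting material
2 | 2-phenylethanol | OCCc1ccccc1 | starting material
3 | 2-phenylethyl undec-10-enoate | C=CCCCCCCCCC(=O)OCCc1ccccc1 | intermediate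
4 | 1-tetradecene | CCCCCCCCCCCCC=C | starting material
5 | 2-phenylethyl (E)-tricos-10-enoate | CCCCCCCCCCCC/C=C/CCCCCCCCC(=O)OCCc1ccccc1 | intermediate
6 | 2-phenylethyl tricosanoate | CCCCCCCCCCCCCCCCCCCCCCC(=O)OCCc1ccccc1 | target

Total step count: 3
Longest linear sequence: 3 steps (1 → 3 → 5 → 6)

Steps most likely to fail, in descending order of risk

**Step 2.** The exchange between two equally reactive terminal alkenes may stay too close to the statistical distribution. Hydride-mediated walking of a double bond before exchange, or internal-alkene isomers carried in with technical-grade 4, may also blur the chain length by one carbon in a way that chromatography cannot repair. The fallback makes the same C10=C11 bond by carbonyl olefination, which fixes the carbon count by construction. Setting out from 3, ozonolysis (O3, CH2Cl2, −78 °C; then Me2S) should remove the terminal CH2 and give 2-phenylethyl 10-oxodecanoate F1. Separately, commercial 1-bromotridecane and PPh3 (MeCN, reflux) should give tridecyl(triphenyl)phosphonium bromide F2. NaHMDS in THF at −78 °C should convert this salt into tridecylidene(triphenyl)phosphorane F3. Wittig reaction of this ylide with the aldehyde at −78 °C to rt, where the ester is left alone, should give 2-phenylethyl (Z)-tricos-10-enoate F4. Hydrogenation of the Z alkene under the conditions of step 3 brings the sequence back to the route at 6.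

**Step 3.** Hydrogen uptake may stall because the palladium surface is poisoned by traces of ruthenium, phosphine or quinone carried over from step 2. The fallback replaces surface catalysis by a metal-free concerted transfer of two hydrogens. Setting out from 5, excess p-toluenesulfonyl hydrazide with NaOAc in refluxing DME–H2O should release diazene (diimide) F5. Diimide delivers both hydrogens to C10=C11 through a cyclic six-centre transition state, with loss of nitrogen, and leaves the ester and arene untouched. The sequence comes back to the route at 6.

**Step 1.** The equilibrium may not be shifted fully. Prolonged heating with acid may also start inward migration of the terminal alkene, which would later falsify the chain length in step 2. The fallback is an irreversible acyl transfer under basic conditions. Setting out from 1, oxalyl chloride with catalytic DMF (CH2Cl2, 0 °C to rt) should give undec-10-enoyl chloride F6. This chloride should acylate 2 in the presence of Et3N and catalytic DMAP (CH2Cl2, 0 °C), and the sequence comes back to the route at 3.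

Further compounds
F1 | step 2 | 2-phenylethyl 10-oxodecanoate | O=CCCCCCCCCC(=O)OCCc1ccccc1
F2 | step 2 | tridecyl(triphenyl)phosphonium bromide | CCCCCCCCCCCCC[P+](c1ccccc1)(c1ccccc1)c1ccccc1.[Br-]
F3 | step 2 | tridecylidene(triphenyl)phosphorane | CCCCCCCCCCCCC=P(c1ccccc1)(c1ccccc1)c1ccccc1
F4 | step 2 | 2-phenylethyl (Z)-tricos-10-enoate | CCCCCCCCCCCC/C=C\CCCCCCCCC(=O)OCCc1ccccc1
F5 | step 3 | diazene (diimide) | N=N
F6 | step 1 | undec-10-enoyl chloride | C=CCCCCCCCCC(=O)Cl
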